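**Plan**

- Retrosynthesis: the last skeletal cuts are N11–C10a and N12–C12a (pyrrole rings D and B), made on a precursor whose N11 and N12 are joined by an oxalyl bridge. Before that come the two oxalyl N–C(O) bonds, the biaryl bonds C6a–C6b and C4b–C4a, and the C–Br and thiadiazole bonds back to 4,5-dimethoxybenzene-1,2-diamine.
- Forward: ring C is bought with both nitrogens and both methoxy groups in place. It is masked as a benzothiadiazole and dibrominated, and rings A and E are attached as 4-chlorophenyl groups by Suzuki–Miyaura coupling.
- After unmasking, the two nitrogens are tied into a quinoxaline-2,3-dione. Rings B and D then close in one flask by twofold palladium-catalysed oxidative C–H amination, and methanolysis removes the bridge.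
- Enabling feature: Cl at C2 and C9 lies para to the biaryl carbons C4a and C6b, so rings A and E are symmetric 4-chlorophenyl groups with equivalent ortho C–H bonds. N11 and N12 sit on the adjacent carbons C11a and C11b of ring C, the right spacing for a two-carbon tether.
- Stereochemistry: none; the target is achiral.

Key step: step 6

Remark: indolo[2,3-a]carbazole numbering is used for all cyclised compounds, and 1 is taken as the free base (with the dihydrochloride, two more equivalents of Et3N go into step 1).

**Route**

Step 1
Reactants: 1 4,5-dimethoxybenzene-1,2-diamine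
Product: 3 5,6-dimethoxy-2,1,3-benzothiadiazole, via N-sulfinylamine 2 (not isolated)
Conditions: SOCl2 (2.2 equiv), Et3N (4.5 equiv), CH2Cl2, 0 °C to reflux
Reagents that add atoms: thionyl chloride, O=S(Cl)Cl
Why: Condensation of an o-phenylenediamine with SOCl2 (N-sulfinylation, then cyclodehydration, the second equivalent of SOCl2 taking up the water) is the standard benzothiadiazole synthesis, and the thiadiazole masks both nitrogens against oxidation while making the ring electron-poor for the later coupling.

Step 2
Reactants: 3 5,6-dimethoxy-2,1,3-benzothiadiazole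
Product: 5 4,7-dibromo-5,6-dimethoxy-2,1,3-benzothiadiazole, via monobromide 4 (not isolated)
Conditions: Br2 (3 equiv), AcOH/CH2Cl2, rt, dark
Reagents that add atoms: bromine, BrBr
Why: Electrophilic aromatic bromination can only occur at C4 and C7, the two free positions, each activated by an ortho methoxy group, and this dibromination is routine for 5,6-dialkoxybenzothiadiazoles.

Step 3
Reactants: 5 4,7-dibromo-5,6-dimethoxy-2,1,3-benzothiadiazole; 6 4-chlorophenylboronic acid
Product: 8 4,7-bis(4-chlorophenyl)-5,6-dimethoxy-2,1,3-benzothiadiazole, via monoaryl bromide 7 (not isolated)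
Conditions: 6 (2.6 equiv), Pd(PPh3)4 (5 mol%), K2CO3 (2 M aq), toluene/EtOH, 90 °C
Reagents that add atoms: none
Why: In this twofold Suzuki–Miyaura coupling, zerovalent palladium carrying PPh3 inserts readily into the C–Br bonds of the electron-poor benzothiadiazole but not into aryl C–Cl bonds, so the chlorines of 6 and of the product should survive.

Step 4
Reactants: 8 4,7-bis(4-chlorophenyl)-5,6-dimethoxy-2,1,3-benzothiadiazole
Product: 9 3,6-bis(4-chlorophenyl)-4,5-dimethoxybenzene-1,2-diamine
Conditions: Zn dust (10 equiv), AcOH, 70 °C, N2; NaHCO3 work-up, crude 9 used at once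
Reagents that add atoms: none
Why: Dissolving-metal reduction cleaves both N–S bonds of the thiadiazole and expels sulfur as H2S, the usual unmasking of benzothiadiazoles to o-phenylenediamines, and aryl chlorides and methyl ethers are inert to Zn/AcOH.

Step 5
Reactants: 9 3,6-bis(4-chlorophenyl)-4,5-dimethoxybenzene-1,2-diamine
Product: 11 5,8-bis(4-chlorophenyl)-6,7-dimethoxy-1,4-dihydroquinoxaline-2,3-dione, via oxamate ester 10 (not isolated)
Conditions: diethyl oxalate (neat, 10 equiv), N2, 150 °C, EtOH distilled off
Reagents that add atoms: diethyl oxalate, CCOC(=O)C(=O)OCC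
Why: Double aminolysis of diethyl oxalate (intermolecular amide formation to 10, then six-membered lactamisation) is the classical condensation to quinoxaline-2,3-diones, and the intramolecular second acylation, driven by removal of ethanol, should offset the hindrance of the flanking aryl rings.

Step 6
Reactants: 11 5,8-bis(4-chlorophenyl)-6,7-dimethoxy-1,4-dihydroquinoxaline-2,3-dione
Product: 13 2,9-dichloro-5,6-dimethoxy-11,12-oxalylindolo[2,3-a]carbazole, via monocyclised lactam 12 (not isolated)
Conditions: Pd(OAc)2 (20 mol%), O2 (1 atm), DMSO, 4 Å MS, 120 °C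
Reagents that add atoms: none
Why: Proposed new method: each amidate nitrogen of the cyclic oxamide binds divalent palladium, acetate-assisted cleavage (concerted metalation–deprotonation) of an ortho C–H of the neighbouring 4-chlorophenyl ring gives a six-membered N,C-palladacycle, and C–N reductive elimination forms the N–aryl bond and zerovalent palladium, which O2 in DMSO reoxidises; the closest known reaction is the Pd(OAc)2/O2 cyclisation of 2-acetamidobiaryls to N-acetylcarbazoles, and new here are an amide nitrogen held in a lactam ring and two closures on one core. Ring D closes by N11–C10a bond formation and ring B by N12–C12a bond formation, each through reductive elimination that contracts the six-membered palladacycle to the five-membered pyrrole, first to 12 and then to 13. The oxalyl bridge locks each N–Pd bond into the position peri to the flanking aryl ring, makes N,N'-chelation of palladium by the vicinal diamide impossible, and replaces two clashing N-substituents in the N11/N12 bay by one six-membered ring of the kind found in N11,N12-bridged indolocarbazoles. With O2 as a mild terminal oxidant the electron-rich diamide should not be drained into an o-quinone diimine, the pathway expected for open-chain vicinal bis-sulfonamides with hypervalent iodine oxidants. The step needs N–C bond formation only at an aryl ortho carbon, and the two ortho C–H bonds of each 4-chlorophenyl ring are equivalent, so the chlorines must end at C2 and C9. Ligand-free palladium should leave the aryl C–Cl bonds alone, and no stereocentre is formed.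

Step 7
Reactants: 13 2,9-dichloro-5,6-dimethoxy-11,12-oxalylindolo[2,3-a]carbazole
Product: 15 borregomycin E, via N11-oxalyl ester 14 (not isolated)
Conditions: K2CO3 (0.5 equiv), MeOH/THF (1:1), rt
Reagents that add atoms: none
Why: N-Acylcarbazole-type amides, whose nitrogen lone pair belongs to the aromatic sextet, are cleaved readily by methoxide, so methanolysis should break both N–C(O) bonds in turn and release dimethyl oxalate without touching the aryl chlorides or methyl ethers.

**Compound list**

1 | 4,5-dimethoxybenzene-1,2-diamine | COc1cc(N)c(N)cc1OC | starting material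
2 | 2-amino-4,5-dimethoxy-N-sulfinylaniline | COc1cc(N)c(N=S=O)cc1OC | intermediate
3 | 5,6-dimethoxy-2,1,3-benzothiadiazole | COc1cc2nsnc2cc1OC | intermediate
4 | 4-bromo-5,6-dimethoxy-2,1,3-benzothiadiazole | COc1cc2nsnc2c(Br)c1OC | intermediate
5 | 4,7-dibromo-5,6-dimethoxy-2,1,3-benzothiadiazole | COc1c(OC)c(Br)c2nsnc2c1Br | intermediate
6 | 4-chlorophenylboronic acid | OB(O)c1ccc(Cl)cc1 | starting material
7 | 4-bromo-7-(4-chlorophenyl)-5,6-dimethoxy-2,1,3-benzothiadiazole | COc1c(OC)c(-c2ccc(Cl)cc2)c2nsnc2c1Br | intermediate
8 | 4,7-bis(4-chlorophenyl)-5,6-dimethoxy-2,1,3-benzothiadiazole | COc1c(OC)c(-c2ccc(Cl)cc2)c2nsnc2c1-c1ccc(Cl)cc1 | intermediate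
9 | 3,6-bis(4-chlorophenyl)-4,5-dimethoxybenzene-1,2-diamine | COc1c(OC)c(-c2ccc(Cl)cc2)c(N)c(N)c1-c1ccc(Cl)cc1 | intermediate
10 | ethyl 2-{[2-amino-3,6-bis(4-chlorophenyl)-4,5-dimethoxyphenyl]amino}-2-oxoacetate | CCOC(=O)C(=O)Nc1c(N)c(-c2ccc(Cl)cc2)c(OC)c(OC)c1-c1ccc(Cl)cc1 | intermediate
11 | 5,8-bis(4-chlorophenyl)-6,7-dimethoxy-1,4-dihydroquinoxaline-2,3-dione | COc1c(OC)c(-c2ccc(Cl)cc2)c2NC(=O)C(=O)Nc2c1-c1ccc(Cl)cc1 | intermediate
12 | 9-chloro-4-(4-chlorophenyl)-5,6-dimethoxy-3H-pyrazino[3,2,1-jk]carbazole-1,2-dione (ring D closed; lactam N–H and its 4-chlorophenyl neighbour still open) | COc1c(OC)c2c3ccc(Cl)cc3n3c2c(NC(=O)C3=O)c1-c1ccc(Cl)cc1 | intermediate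
13 | 2,9-dichloro-5,6-dimethoxy-11,12-oxalylindolo[2,3-a]carbazole (N11 and N12 joined by a –C(=O)–C(=O)– bridge, hexacyclic) | COc1c(OC)c2c3ccc(Cl)cc3n3c2c2n(C(=O)C3=O)c3cc(Cl)ccc3c12 | intermediate
14 | methyl 2-(2,9-dichloro-5,6-dimethoxy-12H-indolo[2,3-a]carbazol-11-yl)-2-oxoacetate | COc1c(OC)c2c3ccc(Cl)cc3n(C(=O)C(=O)OC)c2c2[nH]c3cc(Cl)ccc3c12 | intermediate
15 | borregomycin E (2,9-dichloro-5,6-dimethoxy-11,12-dihydroindolo[2,3-a]carbazole) | COc1c(OC)c2c3ccc(Cl)cc3[nH]c2c2[nH]c3cc(Cl)ccc3c12 | target

**Step count**

Total steps: 7. Longest linear sequence: 7 steps (1 to 15).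

**Steps most likely to fail**

1. Step 6. Palladation may not occur at a nitrogen held in the lactam ring. C–N reductive elimination from divalent palladium may also be too slow for the weakly nucleophilic oxamide nitrogen, so that the reaction stalls after the first closure. The bridge may also open hydrolytically at 120 °C. The fallback forms the same two N–aryl bonds by nucleophilic displacement of fluoride instead of C–H oxidation. It sets out from dibromide 5. Suzuki–Miyaura coupling with (4-chloro-2-fluorophenyl)boronic acid (OB(O)c1ccc(Cl)cc1F) under the conditions of step 3 should give 4,7-bis(4-chloro-2-fluorophenyl)-5,6-dimethoxy-2,1,3-benzothiadiazole F1. Zn/AcOH should unmask 3,6-bis(4-chloro-2-fluorophenyl)-4,5-dimethoxybenzene-1,2-diamine F2. KN(SiMe3)2 (3 equiv) in THF/toluene at 80 °C should then convert each amino group into its potassium anilide, which displaces the ortho fluoride of the neighbouring ring. This intramolecular SNAr is the transition-metal-free carbazole closure known for 2'-fluorobiaryl-2-amines. It closes rings B and D and comes back to the route at 15.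

2. Step 5. The second acylation has to occur at an amino group flanked by an aryl ring and may be slow, and the electron-rich diamine may oxidise at 150 °C before it condenses. The fallback installs the tether before the aryl groups and sets out from dibromide 5. Zn/AcOH should give the less hindered 3,6-dibromo-4,5-dimethoxybenzene-1,2-diamine F3. Condensation with diethyl oxalate should give 5,8-dibromo-6,7-dimethoxy-1,4-dihydroquinoxaline-2,3-dione F4. Twofold Suzuki–Miyaura coupling with 6 (Pd(dppf)Cl2, K2CO3, dioxane/water, 100 °C) then comes back to the route at 11.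

3. Step 3. The coupling may stall after the first arylation at the second, doubly ortho-substituted C–Br bond. The boronic acid may be lost by protodeboronation or homocoupling, and under forcing conditions insertion into C–Cl would begin. The fallback attaches the aryl rings first and the nitrogens afterwards, and sets out from boronic acid 6. Suzuki–Miyaura coupling with commercial 1,4-dibromo-2,3-dimethoxybenzene (COc1c(Br)ccc(Br)c1OC), whose C–Br bonds each have only one ortho substituent, should give 1,4-bis(4-chlorophenyl)-2,3-dimethoxybenzene F5. Nitration (fuming HNO3, AcOH/CH2Cl2) para to each methoxy group of the central ring, the route used for 4,5-dinitroveratrole, should give 1,4-bis(4-chlorophenyl)-2,3-dimethoxy-5,6-dinitrobenzene F6. Fe powder in AcOH then reduces both nitro groups and comes back to the route at 9.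

**Further compounds**

F1 | step 6 | 4,7-bis(4-chloro-2-fluorophenyl)-5,6-dimethoxy-2,1,3-benzothiadiazole | COc1c(OC)c(-c2ccc(Cl)cc2F)c2nsnc2c1-c1ccc(Cl)cc1F
F2 | step 6 | 3,6-bis(4-chloro-2-fluorophenyl)-4,5-dimethoxybenzene-1,2-diamine | COc1c(OC)c(-c2ccc(Cl)cc2F)c(N)c(N)c1-c1ccc(Cl)cc1F
F3 | step 5 | 3,6-dibromo-4,5-dimethoxybenzene-1,2-diamine | COc1c(OC)c(Br)c(N)c(N)c1Br
F4 | step 5 | 5,8-dibromo-6,7-dimethoxy-1,4-dihydroquinoxaline-2,3-dione | COc1c(OC)c(Br)c2NC(=O)C(=O)Nc2c1Br
F5 | step 3 | 1,4-bis(4-chlorophenyl)-2,3-dimethoxybenzene | COc1c(OC)c(-c2ccc(Cl)cc2)ccc1-c1ccc(Cl)cc1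
F6 | step 3 | 1,4-bis(4-chlorophenyl)-2,3-dimethoxy-5,6-dinitrobenzene | COc1c(OC)c(-c2ccc(Cl)cc2)c([N+](=O)[O-])c([N+](=O)[O-])c1-c1ccc(Cl)cc1
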